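**Retrosynthetic overview**
1. Target 21 ← silyl ether 20: the two different esters are installed one after the other (C1 by bromination and carboxylate displacement with inversion, C6 by allylic oxidation and acylation) while the side-chain hydroxyl stays silylated.
2. trans-Hydrindan-2-one 13 ← trans-fused cyclobutanol 11: an epoxide-triggered semipinacol 1,2-shift expands the four-membered ring to the cyclopentanone and sets the aldol stereodiad (key step).
3. 11 ← cyclobutanone 8 + (Z)-propenyllithium; 8 ← head-to-tail [2+2] photoadduct 6 of (R)-cryptone 4 and 1,1-dimethoxyethene, then methylenation and ketal hydrolysis.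
4. 4 ← 3-methylbutanal + but-3-en-2-one (organocatalytic Michael addition, aldol condensation).
5. Ring order: six-membered ring, then cyclobutane, then ring expansion to the five-membered ring.

Assumption: the target is taken exactly as the SMILES defines it (side-chain carbinol S, 2-methylbutanoate R, enoate E), and position labels in each step follow the systematic name of the compound of that step.

**Step 1**
Reactants: 1 3-methylbutanal; 2 but-3-en-2-one
Product: 4 (4R)-4-(propan-2-yl)cyclohex-2-en-1-one, via keto aldehyde 3 (not isolated)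
Conditions: (R)-2-[methoxy(diphenyl)methyl]pyrrolidine (5 mol%), ethyl 3,4-dihydroxybenzoate (20 mol%), neat, 4 °C; then LiOH (0.2 equiv), i-PrOH, rt
Reagents that add atoms: none
Why: Enamine-catalysed Michael addition (the diphenylmethyl group shields one enamine face, which sets the isopropyl-bearing stereocenter as R) followed by intramolecular aldol condensation, i.e. an organocatalytic Robinson-type annulation.

**Step 2**
Reactants: 4 (4R)-4-(propan-2-yl)cyclohex-2-en-1-one; 5 1,1-dimethoxyethene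
Product: 6 (1S,5R,6R)-7,7-dimethoxy-5-(propan-2-yl)bicyclo[4.2.0]octan-2-one
Conditions: hν (350 nm, Pyrex), 5 (10 equiv), pentane, −40 °C; rapid chromatography on neutral silica, no base
Reagents that add atoms: none
Why: Enone–alkene [2+2] photocycloaddition: the electron-rich alkene adds head-to-tail (acetal carbon on the β-carbon), the first bond forms anti to the isopropyl group (C6), and the twisted triplet enone closes mainly to the kinetic trans-fused ring junction (C1), which is kept by avoiding base.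

**Step 3**
Reactants: 6 (1S,5R,6R)-7,7-dimethoxy-5-(propan-2-yl)bicyclo[4.2.0]octan-2-one
Product: 8 (1S,5R,6R)-2-methylidene-5-(propan-2-yl)bicyclo[4.2.0]octan-7-one, via methylidene ketal 7 (not isolated)
Conditions: Cp2TiMe2 (2.5 equiv), toluene, 65 °C, dark; then 1 M aq HCl, THF, 0 °C
Reagents that add atoms: dimethyltitanocene (Cp2TiMe2), C[Ti](C)(C1C=CC=C1)C1C=CC=C1; water, O
Why: Non-basic Petasis methylenation converts the epimerisable ketone without touching the trans ring fusion (after which C1 can no longer epimerise), and mild acid hydrolysis of the dimethyl ketal frees the cyclobutanone; no new stereocenter.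

**Step 4**
Reactants: 8 (1S,5R,6R)-2-methylidene-5-(propan-2-yl)bicyclo[4.2.0]octan-7-one; 9 (1Z)-1-bromoprop-1-ene
Product: 11 (1S,5R,6R,7R)-2-methylidene-5-(propan-2-yl)-7-[(1Z)-prop-1-en-1-yl]bicyclo[4.2.0]octan-7-ol, via (1Z)-prop-1-en-1-yllithium 10 (not isolated)
Conditions: 9 (1.5 equiv), t-BuLi (3.0 equiv), Et2O, −78 °C; then 8, −78 °C; H2O quench
Reagents that add atoms: none
Why: Lithium–halogen exchange keeps the Z geometry, and 1,2-addition to the strained ketone occurs on the face syn to H-6, because in the twisted trans-fused cyclobutanone the pseudo-axial H-1 sits over the other face; this gives the 7R carbinol.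

**Step 5**
Reactants: 11 (1S,5R,6R,7R)-2-methylidene-5-(propan-2-yl)-7-[(1Z)-prop-1-en-1-yl]bicyclo[4.2.0]octan-7-ol
Product: 13 (1R,3aS,7R,7aR)-4-methylidene-7-(propan-2-yl)-1-[(1S)-1-[(triethylsilyl)oxy]ethyl]octahydro-2H-inden-2-one, via epoxy alcohol 12 (not isolated)
Conditions: VO(acac)2 (5 mol%), t-BuOOH (1.3 equiv, decane solution), CH2Cl2, 0 °C; then 2,6-lutidine (4 equiv), Et3SiOTf (2.5 equiv), −78 → −40 °C
Reagents that add atoms: tert-butyl hydroperoxide, CC(C)(C)OO; triethylsilyl trifluoromethanesulfonate, CC[Si](CC)(CC)OS(=O)(=O)C(F)(F)F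
Why: Proposed new method: a one-flask relay of hydroxyl-directed epoxidation into a silyl-triflate-triggered semipinacol ring expansion on a trans-fused bicyclo[4.2.0]octan-7-ol, a substrate class on which this sequence has not been shown; the vanadium alkoxide of 11 (pentavalent after oxidation by the hydroperoxide) delivers oxygen to the alkene face exposed when allylic 1,3-strain puts the small ring CH2 (C8), not the bridgehead C6 flanked by the isopropyl group, next to the Z-methyl, giving the (2S,3S)-oxirane 12; Et3SiOTf then silylates the oxirane oxygen and the antiperiplanar, more substituted C6–C7 bond migrates with retention at C6 and inversion at the oxirane carbon, driven by release of the strain of the trans-fused four-membered ring, so the trans fusion is carried into the hydrindanone, C1 (R) and the carbinol carbon (S) are set together and the silyl group ends on the new oxygen; the closest known reactions are vanadium-catalysed epoxidation of allylic alcohols, the silyl-triflate rearrangement of 2,3-epoxy alcohol derivatives to β-silyloxy carbonyl compounds and epoxide-triggered ring expansion of 1-alkenylcyclobutanols.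

**Step 6**
Reactants: 13 (1R,3aS,7R,7aR)-4-methylidene-7-(propan-2-yl)-1-[(1S)-1-[(triethylsilyl)oxy]ethyl]octahydro-2H-inden-2-one; 14 (2R)-2-methylbutanoic acid
Product: 17 (1R,3R,3aR,4R,7aS)-7-methylidene-2-oxo-4-(propan-2-yl)-3-[(1S)-1-[(triethylsilyl)oxy]ethyl]octahydro-1H-inden-1-yl (2R)-2-methylbutanoate, via silyl enol ether 15 (not isolated), via bromo ketone 16 (not isolated)
Conditions: LiN(SiMe3)2 (1.1 equiv), Me3SiCl, THF, −78 °C; NBS (1.05 equiv), −78 °C; solvent exchange to DMF, 14 (1.5 equiv), Cs2CO3 (1.5 equiv), 0 °C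
Reagents that add atoms: none
Why: Kinetic deprotonation takes the unsubstituted CH2 flank of the ketone, bromine enters cis to the adjacent ring-fusion hydrogen (the other face is blocked by the axial ring-fusion hydrogen across the ring and by the side chain), and SN2 displacement by the cesium carboxylate inverts this center to the required 1R acyloxy configuration.

**Step 7**
Reactants: 17 (1R,3R,3aR,4R,7aS)-7-methylidene-2-oxo-4-(propan-2-yl)-3-[(1S)-1-[(triethylsilyl)oxy]ethyl]octahydro-1H-inden-1-yl (2R)-2-methylbutanoate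
Product: 18 (1R,3R,3aR,4R,6S,7aS)-6-hydroxy-7-methylidene-2-oxo-4-(propan-2-yl)-3-[(1S)-1-[(triethylsilyl)oxy]ethyl]octahydro-1H-inden-1-yl (2R)-2-methylbutanoate
Conditions: SeO2 (0.3 equiv), t-BuOOH (3 equiv), CH2Cl2, 0 °C → rt
Reagents that add atoms: tert-butyl hydroperoxide, CC(C)(C)OO
Why: Selenium dioxide allylic oxidation (ene reaction, then [2,3]-sigmatropic shift) attacks the allylic CH2 in preference to the ring-fusion CH, removes the axial hydrogen and returns oxygen on the same face, giving the axial 6S alcohol with the exocyclic alkene restored.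

**Step 8**
Reactants: 18 (1R,3R,3aR,4R,6S,7aS)-6-hydroxy-7-methylidene-2-oxo-4-(propan-2-yl)-3-[(1S)-1-[(triethylsilyl)oxy]ethyl]octahydro-1H-inden-1-yl (2R)-2-methylbutanoate; 19 (2E)-3-methylpent-2-enoic acid
Product: 20 (1R,3R,3aR,4R,6S,7aS)-7-methylidene-2-oxo-4-(propan-2-yl)-3-[(1S)-1-[(triethylsilyl)oxy]ethyl]octahydro-1H-indene-1,6-diyl 1-[(2R)-2-methylbutanoate] 6-[(2E)-3-methylpent-2-enoate]
Conditions: 19 (2 equiv), DCC (2 equiv), DMAP (0.3 equiv), CH2Cl2, 0 °C → rt
Reagents that add atoms: none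
Why: Steglich esterification of the only free hydroxyl (the side-chain oxygen is silylated); the conditions leave the E alkene geometry and the carbinol configuration unchanged.

**Step 9**
Reactants: 20 (1R,3R,3aR,4R,6S,7aS)-7-methylidene-2-oxo-4-(propan-2-yl)-3-[(1S)-1-[(triethylsilyl)oxy]ethyl]octahydro-1H-indene-1,6-diyl 1-[(2R)-2-methylbutanoate] 6-[(2E)-3-methylpent-2-enoate]
Product: 21 (1R,3R,3aR,4R,6S,7aS)-3-[(1S)-1-hydroxyethyl]-7-methylidene-2-oxo-4-(propan-2-yl)octahydro-1H-indene-1,6-diyl 1-[(2R)-2-methylbutanoate] 6-[(2E)-3-methylpent-2-enoate]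
Conditions: HF·pyridine, THF–pyridine, 0 °C
Reagents that add atoms: none
Why: Buffered fluoride desilylation removes the triethylsilyl ether without touching the two esters, the α-acyloxy ketone or the β-hydroxy ketone; no stereocenter is affected.

**Compound list**
1 | 3-methylbutanal | CC(C)CC=O | starting material
2 | but-3-en-2-one | CC(=O)C=C | starting material
3 | (2R)-5-oxo-2-(propan-2-yl)hexanal | O=C[C@@H](C(C)C)CCC(C)=O | intermediate
4 | (4R)-4-(propan-2-yl)cyclohex-2-en-1-one | O=C1C=C[C@@H](C(C)C)CC1 | intermediate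
5 | 1,1-dimethoxyethene | C=C(OC)OC | starting material
6 | (1S,5R,6R)-7,7-dimethoxy-5-(propan-2-yl)bicyclo[4.2.0]octan-2-one | O=C1[C@@H]2[C@H](C(OC)(OC)C2)[C@@H](C(C)C)CC1 | intermediate
7 | (1S,5R,6R)-7,7-dimethoxy-2-methylidene-5-(propan-2-yl)bicyclo[4.2.0]octane | C=C1[C@@H]2[C@H](C(OC)(OC)C2)[C@@H](C(C)C)CC1 | intermediate
8 | (1S,5R,6R)-2-methylidene-5-(propan-2-yl)bicyclo[4.2.0]octan-7-one | C=C1[C@@H]2[C@H](C(=O)C2)[C@@H](C(C)C)CC1 | intermediate
9 | (1Z)-1-bromoprop-1-ene | C/C=C\Br | starting material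
10 | (1Z)-prop-1-en-1-yllithium | C/C=C\[Li] | intermediate
11 | (1S,5R,6R,7R)-2-methylidene-5-(propan-2-yl)-7-[(1Z)-prop-1-en-1-yl]bicyclo[4.2.0]octan-7-ol | C=C1[C@@H]2[C@H]([C@](O)(/C=C\C)C2)[C@@H](C(C)C)CC1 | intermediate
12 | (1S,5R,6R,7S)-2-methylidene-7-[(2S,3S)-3-methyloxiran-2-yl]-5-(propan-2-yl)bicyclo[4.2.0]octan-7-ol | C=C1[C@@H]2[C@H]([C@](O)([C@H]3O[C@H]3C)C2)[C@@H](C(C)C)CC1 | intermediate
13 | (1R,3aS,7R,7aR)-4-methylidene-7-(propan-2-yl)-1-[(1S)-1-[(triethylsilyl)oxy]ethyl]octahydro-2H-inden-2-one | C=C1[C@@H]2[C@H]([C@H]([C@H](C)O[Si](CC)(CC)CC)C(=O)C2)[C@@H](C(C)C)CC1 | intermediate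
14 | (2R)-2-methylbutanoic acid | CC[C@@H](C)C(=O)O | starting material
15 | triethyl{(1S)-1-[(1R,3aR,7R,7aR)-4-methylidene-7-(propan-2-yl)-2-[(trimethylsilyl)oxy]-3a,4,5,6,7,7a-hexahydro-1H-inden-1-yl]ethoxy}silane | C=C1[C@@H]2[C@H]([C@H]([C@H](C)O[Si](CC)(CC)CC)C(O[Si](C)(C)C)=C2)[C@@H](C(C)C)CC1 | intermediate
16 | (1S,3R,3aS,4R,7aS)-1-bromo-7-methylidene-4-(propan-2-yl)-3-[(1S)-1-[(triethylsilyl)oxy]ethyl]octahydro-2H-inden-2-one | C=C1[C@@H]2[C@H]([C@H]([C@H](C)O[Si](CC)(CC)CC)C(=O)[C@H]2Br)[C@@H](C(C)C)CC1 | intermediate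
17 | (1R,3R,3aR,4R,7aS)-7-methylidene-2-oxo-4-(propan-2-yl)-3-[(1S)-1-[(triethylsilyl)oxy]ethyl]octahydro-1H-inden-1-yl (2R)-2-methylbutanoate | C=C1[C@@H]2[C@H]([C@H]([C@H](C)O[Si](CC)(CC)CC)C(=O)[C@@H]2OC(=O)[C@H](C)CC)[C@@H](C(C)C)CC1 | intermediate
18 | (1R,3R,3aR,4R,6S,7aS)-6-hydroxy-7-methylidene-2-oxo-4-(propan-2-yl)-3-[(1S)-1-[(triethylsilyl)oxy]ethyl]octahydro-1H-inden-1-yl (2R)-2-methylbutanoate | C=C1[C@@H]2[C@H]([C@H]([C@H](C)O[Si](CC)(CC)CC)C(=O)[C@@H]2OC(=O)[C@H](C)CC)[C@@H](C(C)C)C[C@@H]1O | intermediate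
19 | (2E)-3-methylpent-2-enoic acid | CC/C(C)=C/C(=O)O | starting material
20 | (1R,3R,3aR,4R,6S,7aS)-7-methylidene-2-oxo-4-(propan-2-yl)-3-[(1S)-1-[(triethylsilyl)oxy]ethyl]octahydro-1H-indene-1,6-diyl 1-[(2R)-2-methylbutanoate] 6-[(2E)-3-methylpent-2-enoate] | C=C1[C@@H]2[C@H]([C@H]([C@H](C)O[Si](CC)(CC)CC)C(=O)[C@@H]2OC(=O)[C@H](C)CC)[C@@H](C(C)C)C[C@@H]1OC(=O)/C=C(\C)CC | intermediate
21 | (1R,3R,3aR,4R,6S,7aS)-3-[(1S)-1-hydroxyethyl]-7-methylidene-2-oxo-4-(propan-2-yl)octahydro-1H-indene-1,6-diyl 1-[(2R)-2-methylbutanoate] 6-[(2E)-3-methylpent-2-enoate] | C=C1[C@@H]2[C@H]([C@H]([C@H](C)O)C(=O)[C@@H]2OC(=O)[C@H](C)CC)[C@@H](C(C)C)C[C@@H]1OC(=O)/C=C(\C)CC | target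

**Step count and risks**
Total steps: 9. Longest linear sequence: 9 (steps 1 to 9).

Three steps most likely to fail:

Step 2 (trans-fused photoadduct). The trans:cis ratio at the ring junction and the facial selectivity are kinetic and may be modest. The fallback sets out from 4 and comes back at 8, building the ring junction by ionic chemistry instead of photochemistry. 2-Lithio-1,3-dithiane (from 1,3-dithiane and n-BuLi, THF–HMPA, −78 °C) adds in conjugate fashion anti to the isopropyl group and the enolate is trapped with gaseous formaldehyde. This gives (2R,3R,4R)-3-(1,3-dithian-2-yl)-2-(hydroxymethyl)-4-(propan-2-yl)cyclohexan-1-one F1, in which all three substituents are equatorial and C2 can equilibrate. Cp2TiMe2 methylenation then gives [(1S,2R,3R)-2-(1,3-dithian-2-yl)-6-methylidene-3-(propan-2-yl)cyclohexyl]methanol F2, and PPh3 with CCl4 gives 2-[(1R,2S,6R)-2-(chloromethyl)-3-methylidene-6-(propan-2-yl)cyclohexyl]-1,3-dithiane F3. n-BuLi (THF, −30 °C) closes the four-membered ring by intramolecular alkylation of the dithiane anion to (1S,5R,6R)-2-methylidene-5-(propan-2-yl)spiro[bicyclo[4.2.0]octane-7,2'-[1,3]dithiane] F4. MeI with CaCO3 in aqueous MeCN unmasks 8.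

Step 5 (the proposed new relay). The face selectivity of the epoxidation, vanadium-induced cleavage of the cyclobutanol and migration of the wrong ring carbon are the risks. The fallback uses known chemistry, sets out from 8 and comes back at 13, and does not depend on the carbinol configuration. Prop-1-ynyllithium (from propyne and n-BuLi, THF, −78 °C) adds to 8 to give (1S,5R,6R,7S)-2-methylidene-5-(propan-2-yl)-7-(prop-1-yn-1-yl)bicyclo[4.2.0]octan-7-ol F5. Catalytic [(4-CF3C6H4)3P]AuCl with AgSbF6 (CH2Cl2, rt) brings about the known 1,2-shift ring expansion of the 1-alkynylcyclobutanol, with migration of the bridgehead carbon, to (1E,3aS,7R,7aR)-1-ethylidene-4-methylidene-7-(propan-2-yl)octahydro-2H-inden-2-one F6. Copper-catalysed asymmetric conjugate borylation (CuCl, NaOt-Bu, a Josiphos-type bisphosphine of the enantiomer that gives the S carbinol, B2pin2, MeOH, THF) gives (1S,3aS,7R,7aR)-4-methylidene-7-(propan-2-yl)-1-[(1S)-1-(4,4,5,5-tetramethyl-1,3,2-dioxaborolan-2-yl)ethyl]octahydro-2H-inden-2-one F7, with the ring α-center settling trans to the neighbouring ring bond. NaBO3 oxidation with retention gives (1R,3aS,7R,7aR)-1-[(1S)-1-hydroxyethyl]-4-methylidene-7-(propan-2-yl)octahydro-2H-inden-2-one F8, and Et3SiCl with imidazole gives 13.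

Step 6 (C1 acyloxylation with inversion). The bromide can epimerise before displacement and the α-acyloxy ketone can epimerise under the carboxylate base. The fallback sets out from 13 and comes back at 17, using an oxygen electrophile and a neutral inversion. The lithium enolate (LiN(SiMe3)2, THF, −78 °C) is hydroxylated with 2-(phenylsulfonyl)-3-phenyloxaziridine on the same face that bromine takes, giving (1S,3R,3aR,4R,7aS)-1-hydroxy-7-methylidene-4-(propan-2-yl)-3-[(1S)-1-[(triethylsilyl)oxy]ethyl]octahydro-2H-inden-2-one F9. Mitsunobu esterification with 14 (PPh3, DIAD, toluene, 0 °C) inverts the carbinol and gives 17.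

**Further compounds**
F1 | step 2 | (2R,3R,4R)-3-(1,3-dithian-2-yl)-2-(hydroxymethyl)-4-(propan-2-yl)cyclohexan-1-one | O=C1[C@@H](CO)[C@H](C2SCCCS2)[C@@H](C(C)C)CC1
F2 | step 2 | [(1S,2R,3R)-2-(1,3-dithian-2-yl)-6-methylidene-3-(propan-2-yl)cyclohexyl]methanol | C=C1[C@@H](CO)[C@H](C2SCCCS2)[C@@H](C(C)C)CC1
F3 | step 2 | 2-[(1R,2S,6R)-2-(chloromethyl)-3-methylidene-6-(propan-2-yl)cyclohexyl]-1,3-dithiane | C=C1[C@@H](CCl)[C@H](C2SCCCS2)[C@@H](C(C)C)CC1
F4 | step 2 | (1S,5R,6R)-2-methylidene-5-(propan-2-yl)spiro[bicyclo[4.2.0]octane-7,2'-[1,3]dithiane] | C=C1[C@@H]2[C@H](C3(SCCCS3)C2)[C@@H](C(C)C)CC1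
F5 | step 5 | (1S,5R,6R,7S)-2-methylidene-5-(propan-2-yl)-7-(prop-1-yn-1-yl)bicyclo[4.2.0]octan-7-ol | C=C1[C@@H]2[C@H]([C@](O)(C#CC)C2)[C@@H](C(C)C)CC1
F6 | step 5 | (1E,3aS,7R,7aR)-1-ethylidene-4-methylidene-7-(propan-2-yl)octahydro-2H-inden-2-one | C=C1[C@@H]2[C@H](/C(=C\C)C(=O)C2)[C@@H](C(C)C)CC1
F7 | step 5 | (1S,3aS,7R,7aR)-4-methylidene-7-(propan-2-yl)-1-[(1S)-1-(4,4,5,5-tetramethyl-1,3,2-dioxaborolan-2-yl)ethyl]octahydro-2H-inden-2-one | C=C1[C@@H]2[C@H]([C@H]([C@H](C)B3OC(C)(C)C(C)(C)O3)C(=O)C2)[C@@H](C(C)C)CC1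
F8 | step 5 | (1R,3aS,7R,7aR)-1-[(1S)-1-hydroxyethyl]-4-methylidene-7-(propan-2-yl)octahydro-2H-inden-2-one | C=C1[C@@H]2[C@H]([C@H]([C@H](C)O)C(=O)C2)[C@@H](C(C)C)CC1
F9 | step 6 | (1S,3R,3aR,4R,7aS)-1-hydroxy-7-methylidene-4-(propan-2-yl)-3-[(1S)-1-[(triethylsilyl)oxy]ethyl]octahydro-2H-inden-2-one | C=C1[C@@H]2[C@H]([C@H]([C@H](C)O[Si](CC)(CC)CC)C(=O)[C@H]2O)[C@@H](C(C)C)CC1
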